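(Its constants are invented; the result is computed.)

**The ceiling.** At 13 mM the solution is saturated with starting material, which is less than even the smallest charge of solid substrate, 0.060 M.

common to all: enzyme 1.6 µM; time 3.0 min
- Thursday's: solid substrate 0.060 M
- Saturday's: solid substrate 0.10 M
- Tuesday's: solid substrate 0.15 M
- Friday's: solid substrate 0.25 M

- [target] at the end for Thursday's, Saturday's, Tuesday's, Friday's, in this order
- how that number moves from the first to the last of them (rises all the way / falls all the way / falls, then rises / hardly changes / rises, then falls)

- solid, in amounts per volume of the solution: solid substrate
- at the start none of the solid substrate is in solution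
- "hardly changes" means that all values lie within two and a half points (for a concentration: within two and a half percent of the largest)
- run time (Thursday's): 3.0 min

    starting material + enzyme → target + enzyme, rate k1*[starting material]^2*[enzyme]/(1 + ([starting material]/Kh1)^2) (Kh1 = 0.063 M, k1 = 1.3 × 10⁶ M⁻² s⁻¹)
    target → over-reaction product (k2 = 0.0099 s⁻¹)
    solid substrate ⇌ starting material, rate k3*(cs3 - [starting material]) while solid is left; crystals form when [starting material] > cs3 (cs3 = 13 mM, k3 = 0.025 s⁻¹)

**The freeze.** I freeze dissolved starting material where dissolution equals the enzyme's use, and the enzyme stays at 1.6 µM as a catalyst. Dropping the denominator of step 1 gives a quadratic with the level 7.86 mM. The dropped term is 1.56%, since the level lies below 0.063 M. Dissolution at that level delivers 1.29 × 10⁻⁴ M s⁻¹. I carry this as the feed, the quasi-steady-state rate at which material passes through the solution.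

**First number.** Target gains the feed and decays with the rate constant 0.0099 s⁻¹. A feed running from the first moment gives 0.0108 M at 3.0 min.

**The weak link.** That start is wrong: the enzyme's rate goes with the square of the concentration of starting material, and none is in solution at the start. The level fills with a rate constant of 0.0577 s⁻¹, quickly against the run. Integrating the enzyme's shortfall along that filling curve gives a lag of 30.0 s.

**The commitment.** Dissolved material by the end comes to 0.0271 M, so solid remains in each flask and the charge enters no term of the reckoning. With the lag, I commit to 0.0100 M, 0.0100 M, 0.0100 M and 0.0100 M of target in Thursday's, Saturday's, Tuesday's and Friday's flasks, so the row hardly changes.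

The forecast gives 0.01 M, 0.01 M, 0.01 M and 0.01 M, hardly changes, holding that “even the smallest charge never runs out and all four runs behave identically”.

**The flask.** The simulation gives 0.00990 M, 0.00990 M, 0.00990 M and 0.00990 M: hardly changes. In Thursday's flask, starting material stands at 13.0% of the charge after 1.50 min and 13.2% after 3.00 min, and the frozen level is 13.1% of that charge. Friday's flask still holds 6.48% of its charge as solid substrate after 30.0 min. There the feed divided by 0.0099 s⁻¹ comes to 5.19% of the charge, and target stands at 5.16%.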